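**Plan**

1. Each bicyclic half is numbered as a 1-benzoxepine (O1, C2 = CMe2, C3 = CH–O, C5a = C–CH3, C6 = CH carrying the bridge, C7 = C(CH3)–OAc, C9a = CH–O). Half A has the C3 acetate and is (3S,5aS,6S,7R,9aS); half B has the free C3 hydroxyl and is (3S,5aS,6S,7S,9aS).
2. Cuts: first the CH2–CH2 bond of the bridge (half-B primary radical plus half-A 6-methylidene-7-ketone), then C7–CH3 in each half, so that both halves fall back on one 6-(hydroxymethyl)-7-ketone 13.
3. In 13 the ketone C7 sits next to C6–CH2OH and C6 next to the quaternary C5a. This aldol pattern is the product of a semipinacol ring enlargement, so the C5a–C6 bond is cut next. The remaining carbocycle C5a–C9a–C9–C8–C7, with its methyl group and an oxygen on both C9a and C7, is 2-methylcyclopentane-1,3-dione.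
4. Last cuts: O1–C2 (7-endo epoxide opening) and the side chain C5–C4–C3–CMe2 (acrolein Michael addition, Wittig olefination).
5. Forward order of rings: cyclopentane (bought) → trans-fused oxepane (step 5) → cyclohexane by one-carbon enlargement of the cyclopentane (step 9) → halves joined (step 16).
6. Stereochemistry: C5a from CBS desymmetrisation; C9a from Mitsunobu inversion; C3 from Shi epoxidation; C6 from α-ketone equilibration (half B) and axial hydrogen-atom transfer (half A); C7 from equatorial methyl addition (half A) or from peracid attack anti to the axial C5a methyl followed by hydride opening (half B).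

Key step: step 9

Remark on the chemistry: the L-fructose-derived enantiomer of the Shi ketone (ent-Shi ketone) is taken as available. In the cyclopentane intermediates the Why lines use the future benzoxepine locants.

**Route**

Step 1
Reactants: 1 2-methylcyclopentane-1,3-dione; 2 acrolein
Product: 3 3-(1-methyl-2,5-dioxocyclopentyl)propanal
Conditions: H2O, rt
Reagents that add atoms: none
Why: Michael addition of the cyclic 1,3-dione to acrolein in water is a clean C-alkylation that builds the (still prochiral) quaternary carbon, the future C5a, with C5, C4 and C3 attached.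

Step 2
Reactants: 3 3-(1-methyl-2,5-dioxocyclopentyl)propanal
Product: 4 2-methyl-2-(4-methylpent-3-en-1-yl)cyclopentane-1,3-dione
Conditions: i-PrPPh3 I, n-BuLi, THF, 0 °C; then 3, −78 to 0 °C
Reagents that add atoms: isopropyltriphenylphosphonium iodide CC(C)[P+](c1ccccc1)(c1ccccc1)c1ccccc1.[I-]
Why: Wittig olefination with one equivalent of the unstabilised ylide at low temperature should take the aldehyde ahead of the hindered, non-enolisable ring ketones and installs the CMe2 terminus (future C2).

Step 3
Reactants: 4 2-methyl-2-(4-methylpent-3-en-1-yl)cyclopentane-1,3-dione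
Product: 5 (2R,3R)-3-hydroxy-2-methyl-2-(4-methylpent-3-en-1-yl)cyclopentan-1-one
Conditions: (S)-2-methyl-CBS-oxazaborolidine (0.2 equiv), catecholborane, toluene, −78 °C
Reagents that add atoms: none
Why: Corey–Bakshi–Shibata reduction used as a desymmetrising mono-reduction: the catalyst should set the carbinol as R and hydride should enter on the carbonyl face syn to the methyl group, so the quaternary carbon (future C5a) becomes R and the hydroxyl stands cis to the chain.

Step 4
Reactants: 5 (2R,3R)-3-hydroxy-2-methyl-2-(4-methylpent-3-en-1-yl)cyclopentan-1-one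
Product: 7 (2R,3S)-3-hydroxy-2-methyl-2-(4-methylpent-3-en-1-yl)cyclopentan-1-one, via inverted 4-nitrobenzoate 6 (not isolated)
Conditions: 4-nitrobenzoic acid, PPh3, DIAD, THF, 0 °C to rt; then K2CO3, MeOH, 0 °C
Reagents that add atoms: 4-nitrobenzoic acid OC(=O)c1ccc(cc1)[N+](=O)[O-]
Why: Mitsunobu reaction (SN2 at the carbinol) followed by transesterification in the same flask inverts the future C9a, so that its oxygen and the side chain are trans as the trans ring fusion requires; the quaternary α-carbon excludes β-elimination through an enolate.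

Step 5
Reactants: 7 (2R,3S)-3-hydroxy-2-methyl-2-(4-methylpent-3-en-1-yl)cyclopentan-1-one
Product: 9 (3S,5aR,8aS)-3-hydroxy-2,2,5a-trimethyloctahydro-6H-cyclopenta[b]oxepin-6-one, via S-epoxide 8 (not isolated)
Conditions: ent-Shi ketone (0.3 equiv), KHSO5 (Oxone), K2CO3, Bu4NHSO4, MeCN/dimethoxymethane/aqueous buffer, 0 °C; organic phase dried, then BF3·OEt2 (0.1 equiv), CH2Cl2, −78 °C
Reagents that add atoms: potassium peroxymonosulfate OOS(=O)(=O)[O-].[K+]
Why: Shi asymmetric epoxidation with the ent-ketone should give the S-oxirane, and Lewis-acid-catalysed 7-endo epoxide opening by the ring hydroxyl at the tertiary oxirane carbon closes the trans-fused oxepane with C3 untouched (3S), the 6-exo mode being penalised because it would give a trans-fused oxahydrindane.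

Step 6
Reactants: 9 (3S,5aR,8aS)-3-hydroxy-2,2,5a-trimethyloctahydro-6H-cyclopenta[b]oxepin-6-one
Product: 10 (3S,5aR,8aS)-3-[(tert-butyldimethylsilyl)oxy]-2,2,5a-trimethyloctahydro-6H-cyclopenta[b]oxepin-6-one
Conditions: TBSOTf, 2,6-lutidine, CH2Cl2, −78 °C
Reagents that add atoms: tert-butyldimethylsilyl triflate CC(C)(C)[Si](C)(C)OS(=O)(=O)C(F)(F)F
Why: Silyl ether formation on the hindered secondary alcohol needs the silyl triflate, and at −78 °C 2,6-lutidine does not enolise the ketone.

Step 7
Reactants: 10 (3S,5aR,8aS)-3-[(tert-butyldimethylsilyl)oxy]-2,2,5a-trimethyloctahydro-6H-cyclopenta[b]oxepin-6-one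
Product: 11 (3S,5aR,6S,8aS)-3-[(tert-butyldimethylsilyl)oxy]-6-ethenyl-2,2,5a-trimethyloctahydro-2H-cyclopenta[b]oxepin-6-ol
Conditions: CH2=CHMgBr, CeCl3, THF, −78 °C
Reagents that add atoms: vinylmagnesium bromide C=C[Mg]Br
Why: Grignard 1,2-addition in the presence of CeCl3 (to suppress enolisation) to the hindered cyclopentanone, expected from the face opposite the angular methyl; the configuration of this carbinol is lost in step 9.

Step 8
Reactants: 11 (3S,5aR,6S,8aS)-3-[(tert-butyldimethylsilyl)oxy]-6-ethenyl-2,2,5a-trimethyloctahydro-2H-cyclopenta[b]oxepin-6-ol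
Product: 12 (3S,5aR,6R,8aS)-3-[(tert-butyldimethylsilyl)oxy]-2,2,5a-trimethyl-6-(oxiran-2-yl)octahydro-2H-cyclopenta[b]oxepin-6-ol (both oxirane epimers)
Conditions: VO(acac)2 (5 mol %), t-BuOOH, CH2Cl2, 0 °C to rt
Reagents that add atoms: tert-butyl hydroperoxide CC(C)(C)OO
Why: Hydroxyl-directed vanadium-catalysed epoxidation of the tertiary allylic alcohol reaches the unactivated vinyl group; the configuration of the new oxirane carbon needs no control because step 9 ends with equilibration.

Step 9
Reactants: 12 (3S,5aR,6R,8aS)-3-[(tert-butyldimethylsilyl)oxy]-2,2,5a-trimethyl-6-(oxiran-2-yl)octahydro-2H-cyclopenta[b]oxepin-6-ol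
Product: 13 (3S,5aS,6R,9aS)-3-[(tert-butyldimethylsilyl)oxy]-6-(hydroxymethyl)-2,2,5a-trimethyloctahydro-1-benzoxepin-7(2H)-one
Conditions: BF3·OEt2 (0.3 equiv), CH2Cl2, −78 to −20 °C; then basic Al2O3, CH2Cl2, rt
Reagents that add atoms: none
Why: BF3 binds the oxirane oxygen of 12, the C–O bond at the oxirane CH (future C6) lengthens, and the antiperiplanar ring bond from the quaternary carbon (future C5a) shifts from the carbinol carbon to that CH, while the carbinol carbon becomes the C7 ketone and the oxirane CH2–O becomes the hydroxymethyl group. The closest known reaction type is the semipinacol rearrangement of tertiary 2,3-epoxy alcohols, as used to enlarge 1-(oxiran-2-yl)cycloalkanols to 2-(hydroxymethyl)cycloalkanones. No ring is closed by cyclisation: the cyclohexane arises from the cyclopentane by insertion of one carbon between C7 and C5a through a 1,2-alkyl shift, and the trans fusion to the oxepane is carried over. C5a migrates with retention; C6 forms with inversion at the oxirane carbon and, being α to the new ketone, is then equilibrated on basic alumina to the epimer with the equatorial hydroxymethyl group, so both oxirane epimers converge (any residual minor epimer can go into step 10, where C6 becomes planar). The step needs migration of the quaternary carbon and not of the ring CH2: the fully substituted carbon is the better migrating group in a cation-like 1,2-shift, and a monodentate Lewis acid leaves the rotamer with this bond anti to the oxirane C–O bond accessible.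

Step 10
Reactants: 13 (3S,5aS,6R,9aS)-3-[(tert-butyldimethylsilyl)oxy]-6-(hydroxymethyl)-2,2,5a-trimethyloctahydro-1-benzoxepin-7(2H)-one
Product: 15 (3S,5aS,9aS)-3-[(tert-butyldimethylsilyl)oxy]-2,2,5a-trimethyl-6-methylideneoctahydro-1-benzoxepin-7(2H)-one, via primary mesylate 14 (not isolated)
Conditions: MsCl, Et3N, CH2Cl2, 0 °C; then DBU, rt
Reagents that add atoms: none
Why: Mesylation of the β-hydroxy ketone and E1cB elimination give the α-methylene ketone of half A, and both C6 epimers of 13 converge.

Step 11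
Reactants: 15 (3S,5aS,9aS)-3-[(tert-butyldimethylsilyl)oxy]-2,2,5a-trimethyl-6-methylideneoctahydro-1-benzoxepin-7(2H)-one
Product: 16 (3S,5aS,9aS)-3-hydroxy-2,2,5a-trimethyl-6-methylideneoctahydro-1-benzoxepin-7(2H)-one
Conditions: HF·pyridine, pyridine, THF, 0 °C to rt; used at once
Reagents that add atoms: none
Why: Fluoride desilylation frees the C3 hydroxyl of half A before the union, so that only half B still carries a silyl ether when the acetates are introduced.

Step 12
Reactants: 13 (3S,5aS,6R,9aS)-3-[(tert-butyldimethylsilyl)oxy]-6-(hydroxymethyl)-2,2,5a-trimethyloctahydro-1-benzoxepin-7(2H)-one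
Product: 17 [(3S,5aS,6R,9aS)-3-[(tert-butyldimethylsilyl)oxy]-2,2,5a-trimethyl-7-methylidenedecahydro-1-benzoxepin-6-yl]methanol
Conditions: Zn, CH2Br2, TiCl4 (reagent preformed in THF), CH2Cl2, 0 °C to rt
Reagents that add atoms: dibromomethane BrCBr
Why: Lombardo methylenation is non-basic, so the β-hydroxy ketone should neither eliminate nor epimerise at C6, and the reagent tolerates the free hydroxyl.

Step 13
Reactants: 17 [(3S,5aS,6R,9aS)-3-[(tert-butyldimethylsilyl)oxy]-2,2,5a-trimethyl-7-methylidenedecahydro-1-benzoxepin-6-yl]methanol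
Product: 18 spiro-epoxide of 17 at C7 (7S; oxirane oxygen on the face opposite the C5a methyl)
Conditions: m-CPBA, NaHCO3, CH2Cl2, 0 °C
Reagents that add atoms: 3-chloroperoxybenzoic acid OOC(=O)c1cccc(Cl)c1
Why: Prilezhaev epoxidation of the exocyclic alkene should occur on the face opposite the axial C5a methyl (1,3-diaxial shielding of the other face), which places the oxirane oxygen equatorial on C7.

Step 14
Reactants: 18 spiro-epoxide of 17 at C7
Product: 19 (3S,5aS,6R,7S,9aS)-3-[(tert-butyldimethylsilyl)oxy]-6-(hydroxymethyl)-2,2,5a,7-tetramethyldecahydro-1-benzoxepin-7-ol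
Conditions: LiAlH4, THF, 0 °C to rt
Reagents that add atoms: none
Why: Hydride opens the 1,1-disubstituted oxirane at its CH2 terminus (SN2), which leaves the tertiary alcohol equatorial and the new methyl axial, the 7S configuration of half B.

Step 15
Reactants: 19 (3S,5aS,6R,7S,9aS)-3-[(tert-butyldimethylsilyl)oxy]-6-(hydroxymethyl)-2,2,5a,7-tetramethyldecahydro-1-benzoxepin-7-ol
Product: 20 (3S,5aS,6S,7S,9aS)-3-[(tert-butyldimethylsilyl)oxy]-6-(iodomethyl)-2,2,5a,7-tetramethyldecahydro-1-benzoxepin-7-ol
Conditions: I2, PPh3, imidazole, CH2Cl2, 0 °C to rt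
Reagents that add atoms: iodine II
Why: Appel-type iodination converts only the primary alcohol; the tertiary alcohol is inert under these conditions.

Step 16
Reactants: 20 (3S,5aS,6S,7S,9aS)-3-[(tert-butyldimethylsilyl)oxy]-6-(iodomethyl)-2,2,5a,7-tetramethyldecahydro-1-benzoxepin-7-ol; 16 (3S,5aS,9aS)-3-hydroxy-2,2,5a-trimethyl-6-methylideneoctahydro-1-benzoxepin-7(2H)-one
Product: 21 coupled keto diol (half-A 7-ketone with free C3 hydroxyl joined through CH2CH2 to the half-B 7-ol with C3 silyl ether)
Conditions: (Me3Si)3SiH, AIBN (cat.), toluene, 80 °C, slow addition of the silane; 16 in 1.5-fold excess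
Reagents that add atoms: none
Why: Giese radical conjugate addition: the primary radical from the iodide adds to the unhindered CH2 terminus of the α-methylene ketone and forms the central CH2–CH2 bond, and the α-keto radical then takes hydrogen from the silane on the face opposite the axial C5a methyl, which sets C6 of half A with the chain equatorial.

Step 17
Reactants: 21 coupled keto diol
Product: 22 triol (half A: free C3 hydroxyl and axial 7R tertiary alcohol; half B: equatorial 7S tertiary alcohol and C3 silyl ether)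
Conditions: MeMgBr (excess), CeCl3, THF, −78 to 0 °C
Reagents that add atoms: methylmagnesium bromide C[Mg]Br
Why: Grignard addition with CeCl3 to suppress enolisation should come from the equatorial side, because the axial trajectory is blocked by the syn-axial C5a methyl, and so gives the axial tertiary alcohol (7R) of half A; the excess reagent only deprotonates the two free hydroxyls.

Step 18
Reactants: 22 triol
Product: 23 triacetate (C3 and C7 acetates on half A; C7 acetate and C3 silyl ether on half B)
Conditions: Ac2O, DMAP, Et3N, CH2Cl2, 40 °C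
Reagents that add atoms: acetic anhydride CC(=O)OC(C)=O
Why: DMAP-catalysed acyl transfer (Steglich-type acylation) esterifies the secondary and both tertiary alcohols, while the silyl ether keeps the C3 oxygen of half B free of acetate.

Step 19
Reactants: 23 triacetate
Product: 24 CNP0169816.1
Conditions: HF·pyridine, pyridine, THF, rt
Reagents that add atoms: none
Why: Fluoride desilylation under buffered, non-basic conditions leaves the three acetates in place and frees the C3 hydroxyl of half B.

**Compound list**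

1 | 2-methylcyclopentane-1,3-dione | CC1C(=O)CCC1=O | starting material
2 | acrolein (prop-2-enal) | C=CC=O | starting material
3 | 3-(1-methyl-2,5-dioxocyclopentyl)propanal | CC1(CCC=O)C(=O)CCC1=O | intermediate
4 | 2-methyl-2-(4-methylpent-3-en-1-yl)cyclopentane-1,3-dione | CC(C)=CCCC1(C)C(=O)CCC1=O | intermediate
5 | (2R,3R)-3-hydroxy-2-methyl-2-(4-methylpent-3-en-1-yl)cyclopentan-1-one (hydroxyl cis to the chain) | O=C1CC[C@@H](O)[C@@]1(C)CCC=C(C)C | intermediate
6 | (1S,2R)-2-methyl-2-(4-methylpent-3-en-1-yl)-3-oxocyclopentyl 4-nitrobenzoate | O=C1CC[C@H](OC(=O)c2ccc(cc2)[N+](=O)[O-])[C@@]1(C)CCC=C(C)C | intermediate (not isolated)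
7 | (2R,3S)-3-hydroxy-2-methyl-2-(4-methylpent-3-en-1-yl)cyclopentan-1-one (hydroxyl trans to the chain) | O=C1CC[C@H](O)[C@@]1(C)CCC=C(C)C | intermediate
8 | (2R,3S)-2-{2-[(2S)-3,3-dimethyloxiran-2-yl]ethyl}-3-hydroxy-2-methylcyclopentan-1-one | O=C1CC[C@H](O)[C@@]1(C)CC[C@@H]1OC1(C)C | intermediate (not isolated)
9 | (3S,5aR,8aS)-3-hydroxy-2,2,5a-trimethyloctahydro-6H-cyclopenta[b]oxepin-6-one (trans-fused) | O=C1CC[C@@H]2OC(C)(C)[C@@H](O)CC[C@@]12C | intermediate
10 | (3S,5aR,8aS)-3-[(tert-butyldimethylsilyl)oxy]-2,2,5a-trimethyloctahydro-6H-cyclopenta[b]oxepin-6-one | O=C1CC[C@@H]2OC(C)(C)[C@@H](O[Si](C)(C)C(C)(C)C)CC[C@@]12C | intermediate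
11 | (3S,5aR,6S,8aS)-3-[(tert-butyldimethylsilyl)oxy]-6-ethenyl-2,2,5a-trimethyloctahydro-2H-cyclopenta[b]oxepin-6-ol | C=C[C@@]1(O)CC[C@@H]2OC(C)(C)[C@@H](O[Si](C)(C)C(C)(C)C)CC[C@@]12C | intermediate
12 | (3S,5aR,6R,8aS)-3-[(tert-butyldimethylsilyl)oxy]-2,2,5a-trimethyl-6-(oxiran-2-yl)octahydro-2H-cyclopenta[b]oxepin-6-ol (oxirane carbon: both epimers) | O[C@]1(C2CO2)CC[C@@H]3OC(C)(C)[C@@H](O[Si](C)(C)C(C)(C)C)CC[C@@]13C | intermediate
13 | (3S,5aS,6R,9aS)-3-[(tert-butyldimethylsilyl)oxy]-6-(hydroxymethyl)-2,2,5a-trimethyloctahydro-1-benzoxepin-7(2H)-one | O=C1CC[C@@H]2OC(C)(C)[C@@H](O[Si](C)(C)C(C)(C)C)CC[C@@]2(C)[C@@H]1CO | intermediate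
14 | methanesulfonate of the primary alcohol of 13 | O=C1CC[C@@H]2OC(C)(C)[C@@H](O[Si](C)(C)C(C)(C)C)CC[C@@]2(C)[C@@H]1COS(C)(=O)=O | intermediate (not isolated)
15 | (3S,5aS,9aS)-3-[(tert-butyldimethylsilyl)oxy]-2,2,5a-trimethyl-6-methylideneoctahydro-1-benzoxepin-7(2H)-one | O=C1CC[C@@H]2OC(C)(C)[C@@H](O[Si](C)(C)C(C)(C)C)CC[C@@]2(C)C1=C | intermediate
16 | (3S,5aS,9aS)-3-hydroxy-2,2,5a-trimethyl-6-methylideneoctahydro-1-benzoxepin-7(2H)-one | O=C1CC[C@@H]2OC(C)(C)[C@@H](O)CC[C@@]2(C)C1=C | intermediate
17 | [(3S,5aS,6R,9aS)-3-[(tert-butyldimethylsilyl)oxy]-2,2,5a-trimethyl-7-methylidenedecahydro-1-benzoxepin-6-yl]methanol | C=C1CC[C@@H]2OC(C)(C)[C@@H](O[Si](C)(C)C(C)(C)C)CC[C@@]2(C)[C@@H]1CO | intermediate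
18 | spiro-epoxide of 17 at C7 (7S; oxirane oxygen equatorial, CH2 axial) | OC[C@H]1[C@]2(C)CC[C@H](O[Si](C)(C)C(C)(C)C)C(C)(C)O[C@H]2CC[C@@]13CO3 | intermediate
19 | (3S,5aS,6R,7S,9aS)-3-[(tert-butyldimethylsilyl)oxy]-6-(hydroxymethyl)-2,2,5a,7-tetramethyldecahydro-1-benzoxepin-7-ol | OC[C@H]1[C@]2(C)CC[C@H](O[Si](C)(C)C(C)(C)C)C(C)(C)O[C@H]2CC[C@]1(C)O | intermediate
20 | (3S,5aS,6S,7S,9aS)-3-[(tert-butyldimethylsilyl)oxy]-6-(iodomethyl)-2,2,5a,7-tetramethyldecahydro-1-benzoxepin-7-ol | IC[C@H]1[C@]2(C)CC[C@H](O[Si](C)(C)C(C)(C)C)C(C)(C)O[C@H]2CC[C@]1(C)O | intermediate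
21 | coupled keto diol: half-A 7-ketone (free C3 hydroxyl) linked by CH2CH2 to half-B 7-ol (C3 silyl ether) | O[C@H]1CC[C@]2(C)[C@H](CCC(=O)[C@H]2CC[C@H]2[C@]3(C)CC[C@H](O[Si](C)(C)C(C)(C)C)C(C)(C)O[C@H]3CC[C@]2(C)O)OC1(C)C | intermediate
22 | triol: half A with C3 hydroxyl and 7R tertiary alcohol; half B with 7S tertiary alcohol and C3 silyl ether | O[C@H]1CC[C@]2(C)[C@H](CC[C@@](C)(O)[C@H]2CC[C@H]2[C@]3(C)CC[C@H](O[Si](C)(C)C(C)(C)C)C(C)(C)O[C@H]3CC[C@]2(C)O)OC1(C)C | intermediate
23 | triacetate with the C3 silyl ether on half B | CC(=O)O[C@H]1CC[C@]2(C)[C@H](CC[C@@](C)(OC(C)=O)[C@H]2CC[C@H]2[C@]3(C)CC[C@H](O[Si](C)(C)C(C)(C)C)C(C)(C)O[C@H]3CC[C@]2(C)OC(C)=O)OC1(C)C | intermediate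
24 | CNP0169816.1 | CC(=O)O[C@H]1CC[C@]2(C)[C@H](CC[C@@](C)(OC(C)=O)[C@H]2CC[C@H]2[C@]3(C)CC[C@H](O)C(C)(C)O[C@H]3CC[C@]2(C)OC(C)=O)OC1(C)C | target

**Count**

Total steps: 19. Longest linear sequence: 17 (steps 1–9, 12–15, 16–19).

**Steps most likely to fail**

Step 9. The ring CH2 may migrate in competition with the quaternary carbon, which would give the constitutional isomer of the ketone, or the activated oxirane may be captured before any shift occurs. The fallback sets out from 10 and returns at 13. Addition of bis(phenylthio)methyllithium (from bis(phenylthio)methane and n-BuLi, THF, −78 °C) to the ketone gives the bis(phenylsulfanyl)methyl carbinol F1. CuOTf (monovalent copper) and i-Pr2NEt in benzene at 78 °C remove one thiolate, and the ring bond shifts to the sulfur-stabilised cationic carbon, a later transition state that responds more strongly to the electron-richness of the quaternary carbon; this gives the ring-enlarged α-(phenylsulfanyl) ketone F2. Aqueous HCHO with K2CO3 hydroxymethylates the doubly activated carbon regiospecifically to the hydroxymethyl sulfide F3. Bu3SnH with AIBN then cleaves the C–S bond, with hydrogen delivered on the face opposite the C5a methyl, to give 13.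

Step 5. The 7-endo closure may be outrun by 6-exo attack at the secondary oxirane carbon, by capture of the oxirane by the ketone oxygen (bicyclic ketal), or by a hydride shift of the activated oxirane. The fallback sets out from 7 and returns at 9. The epoxidation is run alone and the S-epoxide 8 is isolated. Me3SiOTf and DBU (CH2Cl2, −78 °C; then K2CO3, MeOH) isomerise the trisubstituted oxirane to the isopropenyl carbinol, the allylic alcohol F4, with C3 untouched. Hg(OCOCF3)2 (divalent mercury) in CH2Cl2 then closes the oxepane by Markovnikov 7-exo alkoxymercuration at the tertiary alkene carbon, where no exo/endo choice exists, and gives the organomercurial F5. Bu3SnH replaces mercury by hydrogen to give 9.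

Step 4. Substitution at the neopentyl-type carbinol may be slow, and elimination to the cyclopentenone or ester formation with retention may take over. The fallback sets out from 4 and returns at 7, bypassing 5 and 6. A ketoreductase screened for anti-selective mono-reduction to the (2R,3S) isomer (NADPH recycled with glucose and glucose dehydrogenase, pH 7 buffer, 30 °C) desymmetrises the dione directly to the trans hydroxy ketone, so no inversion step is needed.

Further compounds
F1 | step 9 | (3S,5aR,8aS)-6-[bis(phenylsulfanyl)methyl]-3-[(tert-butyldimethylsilyl)oxy]-2,2,5a-trimethyloctahydro-2H-cyclopenta[b]oxepin-6-ol | O[C@]1(C(Sc2ccccc2)Sc2ccccc2)CC[C@@H]3OC(C)(C)[C@@H](O[Si](C)(C)C(C)(C)C)CC[C@@]13C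
F2 | step 9 | (3S,5aR,9aS)-3-[(tert-butyldimethylsilyl)oxy]-2,2,5a-trimethyl-6-(phenylsulfanyl)octahydro-1-benzoxepin-7(2H)-one (C6 epimers) | O=C1CC[C@@H]2OC(C)(C)[C@@H](O[Si](C)(C)C(C)(C)C)CC[C@@]2(C)C1Sc1ccccc1
F3 | step 9 | (3S,5aR,9aS)-3-[(tert-butyldimethylsilyl)oxy]-6-(hydroxymethyl)-2,2,5a-trimethyl-6-(phenylsulfanyl)octahydro-1-benzoxepin-7(2H)-one (C6 epimers) | O=C1CC[C@@H]2OC(C)(C)[C@@H](O[Si](C)(C)C(C)(C)C)CC[C@@]2(C)C1(CO)Sc1ccccc1
F4 | step 5 | (2R,3S)-3-hydroxy-2-[(3S)-3-hydroxy-4-methylpent-4-en-1-yl]-2-methylcyclopentan-1-one | O=C1CC[C@H](O)[C@@]1(C)CC[C@H](O)C(C)=C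
F5 | step 5 | {[(3S,5aR,8aS)-3-hydroxy-2,5a-dimethyl-6-oxooctahydro-2H-cyclopenta[b]oxepin-2-yl]methyl}mercury trifluoroacetate (C2 epimers) | O=C1CC[C@@H]2OC(C)(C[Hg]OC(=O)C(F)(F)F)[C@@H](O)CC[C@@]12C
F0 | step 4 | none | none
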